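## Analysis of the target

Target 14 is a flavone: a 4-pyranone (ring C) fused to a benzene ring (ring A) through C4a and C8a, with an unsubstituted phenyl ring B at C2. It has no stereocenter and is flat, so the whole problem is one of substitution pattern. Ring A is hexasubstituted, with oxygen on C5, C6, C7 and C8, and ring C carries a fifth oxygen at C3. Only the C5 oxygen is a free hydroxyl; the other four are methyl ethers. The C5 hydroxyl lies peri to the C4 carbonyl and is hydrogen-bonded to it, which makes it the least nucleophilic oxygen but also the one most easily unmasked by a chelating Lewis acid. Sensitive points are the pyranone (hard nucleophiles add at C2 and open it), the very electron-rich ring A (oxidised towards quinones once it bears a free phenol), and the aryl methyl ethers (a Lewis acid can cleave more than one). The difficulty is to build a fully substituted benzene ring without positional isomers and to tell five neighbouring oxygens apart at the end. The strategy rests on C4: this carbonyl carbon is bonded to C4a of ring A and to the C3=C2–phenyl unit, so it can come from carbon monoxide 6 between an aryl iodide and phenylacetylene 7, while a hydroxyl ortho to the iodide becomes O1.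

## Retrosynthetic reasoning

**14 ⇒ 13.** The O–CH3 bond at C5 is cut last, leading back to 3,5,6,7,8-pentamethoxyflavone 13. Of the five ethers in 13, only the C5 ether can form a six-membered chelate with the C4 carbonyl and a boron trihalide, so this is where a single methyl group can be removed. Keeping C5 methylated until the end means no free phenol sits on ring A during the oxidation of ring C. The forward step must stop after one cleavage.

**13 ⇒ 12.** The O–CH3 bond at C3 is cut, giving flavonol 12. The C3 hydroxyl is the only acidic site in 12, so the forward reaction is a plain O-alkylation with no selectivity question.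

**12 ⇒ 10.** The C3–O bond is cut, giving 5,6,7,8-tetramethoxyflavone 10. C3 is accepted as a CH at the ring-forming stage because a terminal alkyne delivers it that way. The oxygen is added afterwards by electrophilic oxygen transfer from a dioxirane to the C2=C3 bond, through epoxide 11, which an acid opens at C2 and which then loses the C3 hydrogen. The forward reaction must oxidise this electron-poor double bond without touching ring A.

**10 ⇒ 5 + 6 + 7.** Three bonds of ring C are cut together: C4a–C4, C4–C3 and O1–C2. This removes ring C completely and leaves iodophenol 5, carbon monoxide 6 and phenylacetylene 7, two of which are commercial. Cutting here rather than at C2–C1′ or within ring A is the most convergent choice, and the adjacent iodine and hydroxyl of 5 fix the ring-fusion regiochemistry. The forward reaction, under a palladium catalyst in a secondary amine, must insert CO before the alkyne couples (giving ynone 8) and then close the six-membered ring rather than a five-membered one (through enaminone 9).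

**5 ⇒ 4.** The C–I bond is cut, giving 2,3,4,5-tetramethoxyphenol 4. This phenol has a single unsubstituted ring carbon, ortho to the hydroxyl, so electrophilic iodination can give only one product. The forward step must substitute without oxidising the phenol.

**4 ⇒ 1.** The phenolic C–O bond is cut, giving commercial 1,2,3,4-tetramethoxybenzene 1. Its two ring hydrogens are equivalent and each is ortho to a methoxy group, so directed metalation gives one aryllithium 2. Borylation to 3 and peroxide oxidation then give 4 in one flask. This is preferred to formylation followed by peroxide oxidation of the aryl aldehyde, which takes two isolations; the classical alkaline version of that oxidation is also unreliable for an aldehyde with no free ortho or para hydroxyl.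

## Alternatives that were turned down

**Alternative 1: ring A grown on a pyranone from a squarate.**
- Disconnection: ring A is removed; C4a–C5 and C8–C8a are cut. C5 to C8 come from dimethyl squarate A4, and rings B and C from 3-methoxy-2-phenyl-4H-pyran-4-one A3.
- Forward key step: A3 is metalated at the ring carbon next to the ring oxygen and added to one carbonyl of A4 to give carbinol A2. Heating A2 opens the cyclobutenone to a dienylketene. Its ketene carbon bonds to the neighbouring pyranone CH and, after tautomerisation, ring A appears as hydroquinone A1 (5,8-dihydroxy-3,6,7-trimethoxyflavone).
- For: the C3 methoxy group and the free C5 hydroxyl are in place as soon as ring A forms. The endgame is one O-methylation at C8, which the chelated C5 hydroxyl should allow selectively. On this point it is stronger than the chosen route, which needs three steps after ring closure.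
- Against: A3 is not commercial and needs its own synthesis. Its metalation must be regioselective on a pyranone that is itself an electrophile for organolithium reagents, so the preparation of A2 is uncertain. A1 is a 5,8-hydroquinone on an electron-rich ring and should oxidise readily to the quinone.
- Comparison: the chosen route makes the same ring A from commercial arene 1 with no regiochemical question and puts its risk in one reaction of a known type, at the price of the longer endgame.

**Alternative 2: C3 inserted as a carbene carbon into a coumaranone.**
- Disconnection: C2–C3 and C3–C4 are cut and C3 is removed as a one-carbon unit, contracting ring C to the furanone of coumaranone A7.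
- Forward key step: A7 is converted into silyl enol ether A6, a 3-silyloxybenzofuran. A dibromo carbene, generated from the haloform and a hindered alkoxide, adds to its C2=C3 bond. The dibromocyclopropane opens with loss of bromide and the silyl group, giving the six-membered ring as 3-bromoflavone A5.
- For: the ring A pattern can come from phenol 4 as in the chosen route, and C3 arrives already functionalised, so ring C needs no oxidation.
- Against: A7 takes several steps (O-alkylation of 4 with an α-halo phenylacetic acid unit, then ring closure on the single free carbon). The alkene of A6 is tetrasubstituted, part of an aromatic furan and flanked by phenyl, and the alkoxide that generates the carbene can also remove the silyl group. The bromine of A5 is a poor precursor of the C3 methoxy group: alkoxides attack 3-haloflavones at C2 and cause ring opening and contraction to five-membered products. A metal-mediated C–O coupling at a hindered vinyl bromide would be needed, followed by the same C5 demethylation as in the chosen route.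
- Comparison: two uncertain steps instead of one, and a longer sequence. It matches the chosen route only in leaving the C5 differentiation to the end.

**Alternative 3: a symmetric aryne annulated with a ketoester enolate.**
- Disconnection: O1–C8a and C4–C4a are cut. Ring A becomes 3,4,5,6-tetramethoxybenzyne A10, released from silyl triflate A9. C2, C3, C4, ring B and the C3 methoxy group come from ketoester A11.
- Forward key step: fluoride liberates A10 from A9. The ketone enolate oxygen of A11 adds to the aryne, and the aryl anion attacks the ester carbonyl and expels methoxide. This closes ring C to give A8, the same compound as 13.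
- For: it is the most convergent plan. The aryne is symmetric, so no regiochemistry arises, and the C3 methoxy group is carried in. This saves steps 4 and 5 of the chosen route, so on endgame economy this alternative is clearly stronger.
- Against: A9 needs about four steps from phenol 4 (ortho-halogenation, O-silylation, silyl migration to carbon, triflation), so the total is no shorter. More seriously, β-ketoester enolates normally attack arynes through carbon; the aryl anion then adds to the ketone and the four-membered alkoxide fragments, a formal insertion into the C–C bond. O-arylation followed by acylation at the ester is the minor pathway and would have to become the only one. An aryne flanked by two methoxy groups is also hindered and poorly electrophilic.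
- Comparison: the three-component coupling of the chosen route is an established reaction type whose ring-size problem has a known solution, and its precursor 5 is two steps from 1. In place of the shorter endgame it offers precedent for every bond-forming event.

Key step: step 3

Remark on the chemistry: 14 is achiral. The only stereogenic compound of the route, epoxide 11, forms as a racemate and both of its stereocenters are erased in the same flask, so no stereocontrol is needed.

## Route

Step 1
Reactants: 1 1,2,3,4-tetramethoxybenzene
Product: 4 2,3,4,5-tetramethoxyphenol, via aryllithium 2 (not isolated), via dimethyl arylboronate 3 (not isolated)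
Conditions: n-BuLi, TMEDA, THF, 0 °C; B(OMe)3, −78 °C → rt; 30% aq. H2O2, AcOH, 0 °C → rt
Reagents that add atoms: hydrogen peroxide, OO
Why: Directed ortho-metalation: the two ring hydrogens of 1 are equivalent and each is ortho to a methoxy group, so a single aryllithium 2 should form. Borylation to 3 and peroxide oxidation of the C–B bond (aryl shift from boron to oxygen) should give the phenol without touching the methyl ethers.

Step 2
Reactants: 4 2,3,4,5-tetramethoxyphenol
Product: 5 2-iodo-3,4,5,6-tetramethoxyphenol
Conditions: NIS, MeCN, 0 °C, dark
Reagents that add atoms: N-iodosuccinimide, O=C1CCC(=O)N1I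
Why: Electrophilic aromatic iodination; the only unsubstituted ring carbon of 4 is ortho to the hydroxyl and para to a methoxy group, so only one iodide can form. Low temperature and exclusion of light should limit oxidation of the electron-rich phenol.

Step 3
Reactants: 5 2-iodo-3,4,5,6-tetramethoxyphenol; 6 carbon monoxide; 7 phenylacetylene
Product: 10 5,6,7,8-tetramethoxyflavone, via ynone 8 (not isolated), via enaminone 9 (not isolated)
Conditions: PdCl2(PPh3)2 (5 mol%), CO (20 atm), Et2NH, 120 °C, autoclave
Reagents that add atoms: none
Why: PdCl2(PPh3)2 is reduced in the amine to zerovalent palladium, which inserts into the C–I bond of 5; migratory insertion of CO gives the aroyl complex of divalent palladium, and amine-assisted alkynylation with 7 followed by reductive elimination forms C4a–C4 and C4–C3 in ynone 8. Et2NH then adds in conjugate fashion to the triple bond of 8 to give enaminone 9, and the ortho hydroxyl attacks the amine-bearing carbon and expels Et2NH, which forms O1–C2 and returns the amine. The closest known reaction type is the palladium-catalysed carbonylative Sonogashira coupling of 2-iodophenols with terminal alkynes, with cyclization in the same flask to chromones and flavones. Ring C closes in the 6-endo-trig mode at the enaminone carbon (overall a 6-endo-dig hydroalkoxylation of the ynone), followed by β-elimination of the amine. No stereocenter is formed. Three selectivities are needed: CO insertion before alkynylation, favoured by CO pressure, the absence of a copper co-catalyst and the electron-rich aryl group on palladium; six-membered rather than 5-exo-dig (aurone) closure, secured by the secondary amine because only the β-carbon of 9 is electrophilic; and a single ring A regiochemistry, fixed in 5 because iodine and hydroxyl are adjacent and no other ring carbon is free. The free phenol needs no protection, since it is the nucleophile of the closing event, and the methyl ethers should be inert to the conditions.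

Step 4
Reactants: 10 5,6,7,8-tetramethoxyflavone
Product: 12 3-hydroxy-5,6,7,8-tetramethoxyflavone, via flavone 2,3-epoxide 11 (not isolated)
Conditions: DMDO (excess), acetone/CH2Cl2, 0 °C → rt; then p-TsOH (cat.), CH2Cl2, rt
Reagents that add atoms: dimethyldioxirane, CC1(C)OO1
Why: Dioxirane epoxidation of the flavone C2=C3 bond, a known way to flavonols, gives the cis-fused racemic epoxide 11; its two stereocenters are set together by concerted syn oxygen transfer and erased at once. Acid opens 11 at C2 to the oxocarbenium ion stabilised by O1 and phenyl, and loss of the C3 hydrogen restores the pyranone as the flavonol. Ring A is fully substituted and conjugated to the carbonyl, so it should resist the oxidant.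

Step 5
Reactants: 12 3-hydroxy-5,6,7,8-tetramethoxyflavone
Product: 13 3,5,6,7,8-pentamethoxyflavone
Conditions: MeI, K2CO3, acetone, reflux
Reagents that add atoms: iodomethane, CI
Why: Williamson O-methylation; the C3 hydroxyl is the only acidic site of 12, and carbonate is too weak a nucleophile to open the pyranone.

Step 6
Reactants: 13 3,5,6,7,8-pentamethoxyflavone
Product: 14 5-hydroxy-3,6,7,8-tetramethoxyflavone
Conditions: BCl3 (1.2 equiv), CH2Cl2, −78 → 0 °C; then aq. HCl
Reagents that add atoms: none
Why: Chelation-controlled Lewis acid ether cleavage: BCl3 binds the C4 carbonyl and the peri C5 oxygen in a six-membered chelate, chloride removes that methyl group, and hydrolysis of the boron chelate releases the hydrogen-bonded phenol. The C3 ether can only form a five-membered chelate and the C6 to C8 ethers none, so a slight excess at low temperature should cleave C5 only.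

## Compound list

1 | 1,2,3,4-tetramethoxybenzene | COc1ccc(OC)c(OC)c1OC | starting material
2 | (2,3,4,5-tetramethoxyphenyl)lithium | [Li]c1cc(OC)c(OC)c(OC)c1OC | intermediate
3 | dimethyl (2,3,4,5-tetramethoxyphenyl)boronate | COB(OC)c1cc(OC)c(OC)c(OC)c1OC | intermediate
4 | 2,3,4,5-tetramethoxyphenol | Oc1cc(OC)c(OC)c(OC)c1OC | intermediate
5 | 2-iodo-3,4,5,6-tetramethoxyphenol | Oc1c(I)c(OC)c(OC)c(OC)c1OC | intermediate
6 | carbon monoxide | [C-]#[O+] | starting material
7 | phenylacetylene | C#Cc1ccccc1 | starting material
8 | 1-(2-hydroxy-3,4,5,6-tetramethoxyphenyl)-3-phenylprop-2-yn-1-one | O=C(C#Cc1ccccc1)c1c(O)c(OC)c(OC)c(OC)c1OC | intermediate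
9 | (E)-3-(diethylamino)-1-(2-hydroxy-3,4,5,6-tetramethoxyphenyl)-3-phenylprop-2-en-1-one (the push–pull double bond is configurationally mobile) | CCN(CC)/C(=C/C(=O)c1c(O)c(OC)c(OC)c(OC)c1OC)c1ccccc1 | intermediate
10 | 5,6,7,8-tetramethoxyflavone | COc1c(OC)c(OC)c2c(=O)cc(-c3ccccc3)oc2c1OC | intermediate
11 | 2,3-epoxy-5,6,7,8-tetramethoxyflavanone (flavone 2,3-oxide; epoxide cis-fused to ring C, racemic, one enantiomer drawn) | COc1c(OC)c(OC)c2C(=O)[C@@H]3O[C@@]3(Oc2c1OC)c1ccccc1 | intermediate
12 | 3-hydroxy-5,6,7,8-tetramethoxyflavone | COc1c(OC)c(OC)c2c(=O)c(O)c(-c3ccccc3)oc2c1OC | intermediate
13 | 3,5,6,7,8-pentamethoxyflavone | COc1c(OC)c(OC)c2c(=O)c(OC)c(-c3ccccc3)oc2c1OC | intermediate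
14 | 5-hydroxy-3,6,7,8-tetramethoxyflavone | COc1c(OC)c(O)c2c(=O)c(OC)c(-c3ccccc3)oc2c1OC | target

## Step count and least certain steps

Total step count: 6. Longest linear sequence: 6 steps (1 → 4 → 5 → 10 → 12 → 13 → 14); 6 and 7 are commercial.

**Step 3 (key step).**
- Risk: oxidative addition into an iodide flanked by two ortho oxygen substituents on a very electron-rich ring may be slow, so hydrodeiodination can compete. The aroyl palladium complex may be captured by the amine (aminocarbonylation) instead of the alkyne. Alkynylation may precede CO insertion, leading to a direct coupling and furan closure. Part of the ynone may close in the five-membered mode.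
- Fallback: it sets out from 5 and rejoins the route at 8, which is closed to 10. The C4 carbon is brought in with the alkyne instead of as CO. Phenol 5 is protected (MOMCl, i-Pr2NEt, CH2Cl2) as 1-iodo-2,3,4,5-tetramethoxy-6-(methoxymethoxy)benzene F1. Iodine–lithium exchange (n-BuLi, THF, −78 °C) gives [2,3,4,5-tetramethoxy-6-(methoxymethoxy)phenyl]lithium F2. This is acylated with the Weinreb amide of phenylpropiolic acid (N-methoxy-N-methyl-3-phenylprop-2-ynamide, a reagent that is not made on the way) to give 1-[2,3,4,5-tetramethoxy-6-(methoxymethoxy)phenyl]-3-phenylprop-2-yn-1-one F3 after an aqueous NH4Cl quench. HCl in MeOH removes the acetal to give ynone 8, and Et2NH in EtOH closes it through 9 to 10, so the amine-directed six-membered closure is kept.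

**Step 4.**
- Risk: oxygen transfer to the electron-poor C2=C3 bond is slow, so the excess oxidant and long reaction time may lead to oxidation of the electron-rich ring A. Epoxide 11 may also open by paths other than loss of the C3 hydrogen.
- Fallback: it sets out from 10 and rejoins at 12. C3 is functionalised as a carbanion instead of as an alkene. LiN(i-Pr)2 in THF at −78 °C deprotonates C3 to give 3-lithio-5,6,7,8-tetramethoxyflavone F4. B(OMe)3 converts it into dimethyl (5,6,7,8-tetramethoxy-4-oxo-2-phenyl-4H-chromen-3-yl)boronate F5, and H2O2 in AcOH oxidises the C–B bond to give 12.

**Step 6.**
- Risk: over-cleavage. The C3 methyl group may be lost through the five-membered chelate, or the C6 methyl group once the C5 oxygen is bound to boron. The boron chelate may also hydrolyse incompletely.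
- Fallback: it sets out from 12 and rejoins at 14. The order of the last two steps is reversed, which moves the selectivity from ether cleavage to O-alkylation. BCl3 in CH2Cl2 cleaves the C5 ether of 12, where no C3 ether competes, to give 3,5-dihydroxy-6,7,8-trimethoxyflavone F6. One equivalent of MeI with K2CO3 in acetone then methylates the C3 hydroxyl, because the chelated C5 hydroxyl is much the less reactive, giving 14.

**Step 2.**
- Risk: oxidative demethylation of the para-methoxyphenol to a quinone by the electrophilic iodine source, in competition with substitution.
- Fallback: it sets out from 4 and rejoins at 5. Iodine is introduced through a carbanion on the protected phenol. Phenol 4 is converted (MOMCl, i-Pr2NEt, CH2Cl2) into 1,2,3,4-tetramethoxy-5-(methoxymethoxy)benzene F7. n-BuLi in THF at 0 °C lithiates the single ring CH, which lies between the acetal oxygen and a methoxy group, and gives the same aryllithium F2 as in the fallback for step 3. Quenching with I2 gives F1, and HCl in MeOH returns 5. F2 made this way can instead be acylated directly as described for step 3, which bypasses the aryl iodide.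

**Step 1.**
- Risk: incomplete lithiation, or further oxidation of the electron-rich phenol during the peroxide treatment.
- Fallback: it sets out from 1 and rejoins at 4. Rieche formylation (Cl2CHOMe, TiCl4, CH2Cl2, 0 °C) gives 2,3,4,5-tetramethoxybenzaldehyde F8. Baeyer–Villiger oxidation with mCPBA in CH2Cl2 gives 2,3,4,5-tetramethoxyphenyl formate F9; aryl migration is favoured by the ortho and para methoxy groups. K2CO3 in MeOH then cleaves the formate to give 4.

## Further compounds

F1 | step 3 | 1-iodo-2,3,4,5-tetramethoxy-6-(methoxymethoxy)benzene | COCOc1c(I)c(OC)c(OC)c(OC)c1OC
F2 | step 3 | [2,3,4,5-tetramethoxy-6-(methoxymethoxy)phenyl]lithium | COCOc1c([Li])c(OC)c(OC)c(OC)c1OC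
F3 | step 3 | 1-[2,3,4,5-tetramethoxy-6-(methoxymethoxy)phenyl]-3-phenylprop-2-yn-1-one | COCOc1c(C(=O)C#Cc2ccccc2)c(OC)c(OC)c(OC)c1OC
F4 | step 4 | 3-lithio-5,6,7,8-tetramethoxyflavone | COc1c(OC)c(OC)c2c(=O)c([Li])c(-c3ccccc3)oc2c1OC
F5 | step 4 | dimethyl (5,6,7,8-tetramethoxy-4-oxo-2-phenyl-4H-chromen-3-yl)boronate | COB(OC)c1c(-c2ccccc2)oc2c(OC)c(OC)c(OC)c(OC)c2c1=O
F6 | step 6 | 3,5-dihydroxy-6,7,8-trimethoxyflavone | COc1c(OC)c(O)c2c(=O)c(O)c(-c3ccccc3)oc2c1OC
F7 | step 2 | 1,2,3,4-tetramethoxy-5-(methoxymethoxy)benzene | COCOc1cc(OC)c(OC)c(OC)c1OC
F8 | step 1 | 2,3,4,5-tetramethoxybenzaldehyde | COc1cc(C=O)c(OC)c(OC)c1OC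
F9 | step 1 | 2,3,4,5-tetramethoxyphenyl formate | COc1cc(OC=O)c(OC)c(OC)c1OC
A1 | alternative 1 | 5,8-dihydroxy-3,6,7-trimethoxyflavone | COc1c(OC)c(O)c2c(=O)c(OC)c(-c3ccccc3)oc2c1O
A2 | alternative 1 | 4-hydroxy-2,3-dimethoxy-4-(5-methoxy-4-oxo-6-phenyl-4H-pyran-2-yl)cyclobut-2-en-1-one (racemic) | COC1=C(OC)C(O)(c2cc(=O)c(OC)c(-c3ccccc3)o2)C1=O
A3 | alternative 1 | 3-methoxy-2-phenyl-4H-pyran-4-one | COc1c(-c2ccccc2)occc1=O
A4 | alternative 1 | dimethyl squarate (3,4-dimethoxycyclobut-3-ene-1,2-dione) | COC1=C(OC)C(=O)C1=O
A5 | alternative 2 | 3-bromo-5,6,7,8-tetramethoxyflavone | COc1c(OC)c(OC)c2c(=O)c(Br)c(-c3ccccc3)oc2c1OC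
A6 | alternative 2 | tert-butyl(dimethyl)[(4,5,6,7-tetramethoxy-2-phenyl-1-benzofuran-3-yl)oxy]silane | COc1c(OC)c(OC)c2c(O[Si](C)(C)C(C)(C)C)c(-c3ccccc3)oc2c1OC
A7 | alternative 2 | 4,5,6,7-tetramethoxy-2-phenyl-1-benzofuran-3(2H)-one (racemic) | COc1c(OC)c(OC)c2c(c1OC)OC(c1ccccc1)C2=O
A8 | alternative 3 | 3,5,6,7,8-pentamethoxyflavone (identical with 13) | COc1c(OC)c(OC)c2c(=O)c(OC)c(-c3ccccc3)oc2c1OC
A9 | alternative 3 | 2,3,4,5-tetramethoxy-6-(trimethylsilyl)phenyl trifluoromethanesulfonate | COc1c(OC)c(OC)c(OS(=O)(=O)C(F)(F)F)c([Si](C)(C)C)c1OC
A10 | alternative 3 | 3,4,5,6-tetramethoxybenzyne | COC1=C(OC)C(OC)=C(OC)C#C1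
A11 | alternative 3 | methyl 2-methoxy-3-oxo-3-phenylpropanoate (racemic) | COC(=O)C(OC)C(=O)c1ccccc1
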